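**Strategy.** Everything rests on cutting ring A across C5–C10 (the quaternary carbon carrying the lactone CH2O, and the central methine of the tricycle) together with C3–C4 (numbering defined below). Ring A, whose C4–C5 edge carries the cis-fused γ-lactone (C18 carbonyl, C19 methylene), is the cyclohexene retron of a Diels–Alder reaction between a 4-substituted butenolide (C4=C5) and an (E)-diene (C10=C1–C2=C3) joined by the C6–C9 chain. One intramolecular [4+2] cycloaddition of this acyclic triene closes rings A and B and sets the C5 quaternary centre and the trans ring fusion. Ring C and the spiro epoxy-lactone follow by vinylogous Michael spirocyclisation of an acylfuranone onto the derived dienyl lactone and enol-lactone epoxidation.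

Key step: step 8

Numbering used for all compounds (clerodane-type): ring A = C1, C2, C3, C4, C5, C10; ring B = C5, C6, C7, C8, C9, C10; ring C = C1, C10, C9, C11, C12 (ketone), C13 (spiro carbon). C14, C15 (acetal CH) and C16 (C=O) complete the spiro lactone; C17 = methyl on C8, C18 = lactone C=O on C4, C19 = OCH2 on C5, C20 = methyl on C9. β is the face of H-10; C19, C20, C17, the C7 oxygen and H-1 are α.

Assumption: the (S,S)-bromoborane controller of step 3 is taken to give the (2S,3R) acid; if a first run shows the opposite sense, its (R,R) antipode is used with no other change.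

**Step 1**
Reactants: 1 4-(tert-butyldimethylsilyloxy)but-1-yne
Product: 3 (E)-5-(tert-butyldimethylsilyloxy)-3-methylpent-2-en-1-ol, via alkenylalane 2 (not isolated)
Conditions: Me3Al, Cp2ZrCl2 (0.25 equiv), CH2Cl2, 0 → 23 °C; then n-BuLi, hexane/THF, −78 °C; (CH2O)n, −78 → 23 °C
Reagents that add atoms: trimethylaluminium C[Al](C)C; paraformaldehyde (as formaldehyde) C=O
Why: Zirconium-catalysed syn-carboalumination of the terminal alkyne (Negishi carboalumination) puts methyl on the internal carbon cis to aluminium, and hydroxymethylation of the derived aluminate with retention fixes the E trisubstituted alkene.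

**Step 2**
Reactants: 3 (E)-5-(tert-butyldimethylsilyloxy)-3-methylpent-2-en-1-ol
Product: 4 (E)-5-(tert-butyldimethylsilyloxy)-3-methylpent-2-enyl propanoate
Conditions: EtCOCl, pyridine, DMAP (cat.), CH2Cl2, 0 °C
Reagents that add atoms: propionyl chloride CCC(=O)Cl
Why: DMAP-catalysed acylation of a primary allylic alcohol with an acid chloride should be clean and creates no stereocentre.

**Step 3**
Reactants: 4 (E)-5-(tert-butyldimethylsilyloxy)-3-methylpent-2-enyl propanoate
Product: 6 (2S,3R)-3-[2-(tert-butyldimethylsilyloxy)ethyl]-2,3-dimethylpent-4-enoic acid, via boron ketene acetal 5 (not isolated)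
Conditions: pre-formed (S,S)-2-bromo-4,5-diphenyl-1,3-bis[3,5-bis(trifluoromethyl)phenylsulfonyl]-1,3,2-diazaborolidine (1.2 equiv), i-Pr2NEt, CH2Cl2, −78 °C, then −20 → 4 °C; aqueous work-up
Reagents that add atoms: none
Why: Enantioselective boron-enolate Ireland–Claisen [3,3] rearrangement in which the ketene acetal with methyl cis to O–B reacts through a chair that places C11 (E alkene) and the enolate methyl pseudo-equatorial and the C9 methyl pseudo-axial, giving the (2S,3R) relationship across the new C8–C9 bond, while the chiral diazaborolidine selects the enantiomeric chair.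

**Step 4**
Reactants: 6 (2S,3R)-3-[2-(tert-butyldimethylsilyloxy)ethyl]-2,3-dimethylpent-4-enoic acid
Product: 7 (2S,3R,4E)-3-[2-(tert-butyldimethylsilyloxy)ethyl]-2,3-dimethylhepta-4,6-dienoic acid
Conditions: vinylboronic acid pinacol ester (2 equiv), Pd(OAc)2 (10 mol %), 1,2-bis(phenylsulfinyl)ethane (10 mol %), 2,6-dimethyl-1,4-benzoquinone (2 equiv), AcOH, dioxane, 23–45 °C
Reagents that add atoms: vinylboronic acid pinacol ester C=CB1OC(C)(C)C(C)(C)O1
Why: Oxidative Heck vinylation of an α-olefin with a vinylboronate should give the E diene, because the quaternary C9 offers no allylic hydrogen and syn β-hydride elimination can only form the conjugated C10=C1 bond.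

**Step 5**
Reactants: 7 (2S,3R,4E)-3-[2-(tert-butyldimethylsilyloxy)ethyl]-2,3-dimethylhepta-4,6-dienoic acid
Product: 9 allyl (4S,5R,6E)-5-[2-(tert-butyldimethylsilyloxy)ethyl]-4,5-dimethyl-3-oxonona-6,8-dienoate, via acyl imidazolide 8 (not isolated)
Conditions: CDI, THF, 23 °C; then Mg(O2CCH2CO2CH2CH=CH2)2, THF, 23 → 45 °C; dilute HCl work-up
Reagents that add atoms: magnesium bis(monoallyl malonate) C=CCOC(=O)CC(=O)[O-].C=CCOC(=O)CC(=O)[O-].[Mg+2]
Why: Masamune–Brooks homologation, in which the acyl imidazolide C-acylates the magnesium malonate half-ester and loses CO2 under near-neutral conditions that should not epimerise C8.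

**Step 6**
Reactants: 9 allyl (4S,5R,6E)-5-[2-(tert-butyldimethylsilyloxy)ethyl]-4,5-dimethyl-3-oxonona-6,8-dienoate; 10 4-bromofuran-2(5H)-one
Product: 11 allyl (4S,5R,6E)-5-[2-(tert-butyldimethylsilyloxy)ethyl]-4,5-dimethyl-3-oxo-2-(5-oxo-2,5-dihydrofuran-3-yl)nona-6,8-dienoate (C2 epimers and enol)
Conditions: NaH (2.1 equiv), THF, 0 °C; then 10, 0 → 23 °C; aq. NH4Cl
Reagents that add atoms: none
Why: Addition–elimination (vinylogous acyl substitution) of the soft β-keto ester enolate at the bromine-bearing β-carbon of the butenolide forms the C5–C6 bond; the new C6 centre is removed in step 7 and enolisation towards C6 protects C8.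

**Step 7**
Reactants: 11 allyl keto ester bearing the butenolide
Product: 13 4-[(3S,4R,5E)-4-[2-(tert-butyldimethylsilyloxy)ethyl]-3,4-dimethyl-2-oxoocta-5,7-dienyl]furan-2(5H)-one, via β-keto acid 12 (not isolated)
Conditions: Pd(PPh3)4 (5 mol %), morpholine (2 equiv), THF, 23 °C
Reagents that add atoms: none
Why: Palladium-catalysed allyl transfer to morpholine (Tsuji–Trost deallylation) followed by spontaneous decarboxylation of the β-keto acid should unveil the ketone under neutral conditions that spare C8, the diene and the butenolide.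

**Step 8**
Reactants: 13 4-[(3S,4R,5E)-4-[2-(tert-butyldimethylsilyloxy)ethyl]-3,4-dimethyl-2-oxoocta-5,7-dienyl]furan-2(5H)-one
Product: 14 12-(tert-butyldimethylsilyloxy)-7-oxo-13,14,15,16-tetranorclerod-1-en-18,19-olide (4β-H; 10β-H; C19, C20 and C17 α; trans-decalin with cis-fused lactone)
Conditions: PhMe (0.005 M), BHT (5 mol %), base-washed sealed tube, 150 °C
Reagents that add atoms: none
Why: On heating, triene 13 should undergo a concerted, thermally allowed [4+2] cycloaddition (intramolecular Diels–Alder reaction of a 1,7,9-decatriene carrying a terminally activated, trisubstituted dienophile), the closest known type being the thermal cyclisation of deca-2,7,9-trienoates and tethered butenolides to octalins. Ring A is closed by the cycloaddition itself (bonds C5–C10 and C3–C4, six-membered, suprafacial on both partners), and ring B is closed in the same event as a six-membered chair-like carbocycle by the C6–C9 tether. C5 and C10 are set trans by the endo transition state (lactone carbonyl under the diene, tether exo), which the E geometry of the diene (tether on the outside position of C10) makes accessible, and C4 is set cis to C19 because the butenolide adds suprafacially. The absolute sense at C5 and C10 is relayed from C8 and C9: in the chair-like tether the C8 methyl is equatorial and the C9 methyl axial, whereas addition to the other butenolide face would force the C8 methyl and the C9 side chain axial. The step needs endo over exo, one π-face over the other, and cycloaddition faster than migration of the butenolide double bond towards the C7 ketone; the sp2 C7 (no axial substituent clashing with the C9 methyl and C19), the neutral non-polar medium and high dilution are meant to secure this.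

**Step 9**
Reactants: 14 tricyclic keto lactone
Product: 15 7α-hydroxy-12-(tert-butyldimethylsilyloxy)-13,14,15,16-tetranorclerod-1-en-18,19-olide
Conditions: L-Selectride (LiBH(s-Bu)3), THF, −78 °C; aq. NH4Cl
Reagents that add atoms: none
Why: Selectride reduction of the ketone from the equatorial direction, because the axial trajectory is blocked by the syn-axial C19 methylene and C9 methyl, should give the axial 7α-alcohol while the lactone is inert at −78 °C.

**Step 10**
Reactants: 15 7α-hydroxy lactone
Product: 18 7α-hydroxy-12-(tert-butyldimethylsilyloxy)-13,14,15,16-tetranorcleroda-1,3-dien-18,19-olide, via C4 phenylselenide 16 (not isolated), via selenoxide 17 (not isolated)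
Conditions: LDA (2.3 equiv), THF, −78 °C; PhSeSePh, HMPA, −78 → −40 °C; then 30 % H2O2, pyridine, CH2Cl2, 0 → 23 °C
Reagents that add atoms: none
Why: α-Selenenylation of the lactone enolate (dianion with the C7 alkoxide) on the convex β-face and selenoxide syn-elimination, which can only use a C3 hydrogen because C5 is quaternary, should give the conjugated 1,3-dienyl lactone.

**Step 11**
Reactants: 18 7α-hydroxy dienyl lactone
Product: 19 7α-acetoxy-12-(tert-butyldimethylsilyloxy)-13,14,15,16-tetranorcleroda-1,3-dien-18,19-olide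
Conditions: Ac2O, DMAP, pyridine, 23 → 50 °C
Reagents that add atoms: acetic anhydride CC(=O)OC(C)=O
Why: DMAP-catalysed acetylation with mild heating should esterify the hindered axial alcohol without changing its configuration.

**Step 12**
Reactants: 19 7α-acetoxy silyl ether
Product: 20 7α-acetoxy-12-hydroxy-13,14,15,16-tetranorcleroda-1,3-dien-18,19-olide
Conditions: HF·pyridine, THF/pyridine, 0 → 23 °C
Reagents that add atoms: none
Why: Buffered fluoride desilylation of the primary silyl ether should leave the acetate and the dienyl lactone untouched.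

**Step 13**
Reactants: 20 primary alcohol
Product: 21 7α-acetoxy-12-oxo-13,14,15,16-tetranorcleroda-1,3-dien-18,19-olide (C12 aldehyde)
Conditions: Dess–Martin periodinane, NaHCO3, CH2Cl2, 0 → 23 °C
Reagents that add atoms: none
Why: Dess–Martin oxidation gives the non-epimerisable aldehyde (C11 is attached to the quaternary C9) under buffered conditions.

**Step 14**
Reactants: 21 C12 aldehyde; 22 3-bromofuran-2(5H)-one
Product: 23 7α-acetoxy-12-hydroxycleroda-1,3,13-triene-18,19:16,15-diolide (C12 epimers)
Conditions: 22 (3 equiv), CrCl2 (6 equiv), NiCl2 (1 mol %), DMF, 23 °C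
Reagents that add atoms: none
Why: Nozaki–Hiyama–Kishi coupling, in which the nickel-derived alkenylchromium of the α-bromobutenolide adds only to the aldehyde in the presence of the lactones and the acetate, forms the C12–C13 bond; the carbinol configuration is erased in step 15.

**Step 15**
Reactants: 23 NHK carbinol
Product: 25 7α-acetoxy-12-oxo-1,13-cyclocleroda-3,14-diene-18,19:16,15-diolide (H-1 α; C16 axial on the β face of C13; C14 equatorial), via 3-acylfuranone 24 (not isolated)
Conditions: Dess–Martin periodinane, NaHCO3, CH2Cl2, 0 °C; filter; then K2CO3 (0.3 equiv), 18-crown-6, MeCN, 23 °C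
Reagents that add atoms: none
Why: Oxidation gives acylfuranone 24, whose γ-deprotonation forms a 3-acyl-2-furanolate that adds through C13 to C1 of the dienyl lactone (intramolecular vinylogous 1,6-Michael addition, 6-exo closure of ring C) and is reprotonated at C2; the reversible addition should settle in the all-trans chair (H-1 α), and the non-chelated enolate rotamer favoured by the crown-complexed cation (C12=O anti to the lactone oxygen) places C16 axial and C14 equatorial at C13.

**Step 16**
Reactants: 25 spiro enol lactone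
Product: 26 target CNP0308057.1 (14,15-epoxide on the lactone face syn to the C12 carbonyl)
Conditions: DMDO (acetone solution), CH2Cl2, −20 → 0 °C
Reagents that add atoms: dimethyldioxirane CC1(C)OO1
Why: Neutral DMDO epoxidation should take the electron-rich enol-lactone C14=C15 bond in preference to the conjugated C3=C4 bond, from the lactone face syn to the flat C12 carbonyl and anti to the C1 methine and C2 methylene that shield the other face.

**Compound list**

1 | 4-(tert-butyldimethylsilyloxy)but-1-yne | C#CCCO[Si](C)(C)C(C)(C)C | starting material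
2 | (E)-[4-(tert-butyldimethylsilyloxy)-2-methylbut-1-enyl]dimethylalane | C/C(CCO[Si](C)(C)C(C)(C)C)=C\[Al](C)C | intermediate
3 | (E)-5-(tert-butyldimethylsilyloxy)-3-methylpent-2-en-1-ol | OC/C=C(\C)CCO[Si](C)(C)C(C)(C)C | intermediate
4 | (E)-5-(tert-butyldimethylsilyloxy)-3-methylpent-2-enyl propanoate | CCC(=O)OC/C=C(\C)CCO[Si](C)(C)C(C)(C)C | intermediate
5 | boron ketene acetal of 4 with the (S,S)-diazaborolidine (methyl cis to O–B) | C/C=C(/OC/C=C(\C)CCO[Si](C)(C)C(C)(C)C)OB1N(S(=O)(=O)c2cc(cc(c2)C(F)(F)F)C(F)(F)F)[C@@H](c2ccccc2)[C@H](c2ccccc2)N1S(=O)(=O)c1cc(cc(c1)C(F)(F)F)C(F)(F)F | intermediate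
6 | (2S,3R)-3-[2-(tert-butyldimethylsilyloxy)ethyl]-2,3-dimethylpent-4-enoic acid | C=C[C@@](C)(CCO[Si](C)(C)C(C)(C)C)[C@H](C)C(=O)O | intermediate
7 | (2S,3R,4E)-3-[2-(tert-butyldimethylsilyloxy)ethyl]-2,3-dimethylhepta-4,6-dienoic acid | C=C/C=C/[C@@](C)(CCO[Si](C)(C)C(C)(C)C)[C@H](C)C(=O)O | intermediate
8 | acyl imidazolide of 7 | C=C/C=C/[C@@](C)(CCO[Si](C)(C)C(C)(C)C)[C@H](C)C(=O)n1ccnc1 | intermediate
9 | allyl (4S,5R,6E)-5-[2-(tert-butyldimethylsilyloxy)ethyl]-4,5-dimethyl-3-oxonona-6,8-dienoate | C=C/C=C/[C@@](C)(CCO[Si](C)(C)C(C)(C)C)[C@H](C)C(=O)CC(=O)OCC=C | intermediate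
10 | 4-bromofuran-2(5H)-one | O=C1C=C(Br)CO1 | starting material
11 | allyl (4S,5R,6E)-5-[2-(tert-butyldimethylsilyloxy)ethyl]-4,5-dimethyl-3-oxo-2-(5-oxo-2,5-dihydrofuran-3-yl)nona-6,8-dienoate (C2 epimers) | C=C/C=C/[C@@](C)(CCO[Si](C)(C)C(C)(C)C)[C@H](C)C(=O)C(C(=O)OCC=C)C1=CC(=O)OC1 | intermediate
12 | β-keto acid from 11 | C=C/C=C/[C@@](C)(CCO[Si](C)(C)C(C)(C)C)[C@H](C)C(=O)C(C(=O)O)C1=CC(=O)OC1 | intermediate
13 | 4-[(3S,4R,5E)-4-[2-(tert-butyldimethylsilyloxy)ethyl]-3,4-dimethyl-2-oxoocta-5,7-dienyl]furan-2(5H)-one | C=C/C=C/[C@@](C)(CCO[Si](C)(C)C(C)(C)C)[C@H](C)C(=O)CC1=CC(=O)OC1 | intermediate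
14 | 12-(tert-butyldimethylsilyloxy)-7-oxo-13,14,15,16-tetranorclerod-1-en-18,19-olide (4β-H; 10β-H) | O=C1C[C@@]23COC(=O)[C@@H]2CC=C[C@@H]3[C@@](C)(CCO[Si](C)(C)C(C)(C)C)[C@@H]1C | intermediate
15 | 7α-hydroxy-12-(tert-butyldimethylsilyloxy)-13,14,15,16-tetranorclerod-1-en-18,19-olide | O[C@@H]1C[C@@]23COC(=O)[C@@H]2CC=C[C@@H]3[C@@](C)(CCO[Si](C)(C)C(C)(C)C)[C@@H]1C | intermediate
16 | 4β-phenylselanyl derivative of 15 | O[C@@H]1C[C@@]23COC(=O)[C@]2([Se]c4ccccc4)CC=C[C@@H]3[C@@](C)(CCO[Si](C)(C)C(C)(C)C)[C@@H]1C | intermediate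
17 | selenoxide of 16 | O[C@@H]1C[C@@]23COC(=O)[C@]2([Se](=O)c4ccccc4)CC=C[C@@H]3[C@@](C)(CCO[Si](C)(C)C(C)(C)C)[C@@H]1C | intermediate
18 | 7α-hydroxy-12-(tert-butyldimethylsilyloxy)-13,14,15,16-tetranorcleroda-1,3-dien-18,19-olide | O[C@@H]1C[C@@]23COC(=O)C2=CC=C[C@@H]3[C@@](C)(CCO[Si](C)(C)C(C)(C)C)[C@@H]1C | intermediate
19 | 7α-acetoxy-12-(tert-butyldimethylsilyloxy)-13,14,15,16-tetranorcleroda-1,3-dien-18,19-olide | CC(=O)O[C@@H]1C[C@@]23COC(=O)C2=CC=C[C@@H]3[C@@](C)(CCO[Si](C)(C)C(C)(C)C)[C@@H]1C | intermediate
20 | 7α-acetoxy-12-hydroxy-13,14,15,16-tetranorcleroda-1,3-dien-18,19-olide | CC(=O)O[C@@H]1C[C@@]23COC(=O)C2=CC=C[C@@H]3[C@@](C)(CCO)[C@@H]1C | intermediate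
21 | 7α-acetoxy-12-oxo-13,14,15,16-tetranorcleroda-1,3-dien-18,19-olide (aldehyde) | CC(=O)O[C@@H]1C[C@@]23COC(=O)C2=CC=C[C@@H]3[C@@](C)(CC=O)[C@@H]1C | intermediate
22 | 3-bromofuran-2(5H)-one | O=C1OCC=C1Br | starting material
23 | 7α-acetoxy-12-hydroxycleroda-1,3,13-triene-18,19:16,15-diolide (C12 epimers) | CC(=O)O[C@@H]1C[C@@]23COC(=O)C2=CC=C[C@@H]3[C@@](C)(CC(O)C2=CCOC2=O)[C@@H]1C | intermediate
24 | 7α-acetoxy-12-oxocleroda-1,3,13-triene-18,19:16,15-diolide (3-acylfuranone) | CC(=O)O[C@@H]1C[C@@]23COC(=O)C2=CC=C[C@@H]3[C@@](C)(CC(=O)C2=CCOC2=O)[C@@H]1C | intermediate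
25 | 7α-acetoxy-12-oxo-1,13-cyclocleroda-3,14-diene-18,19:16,15-diolide (spiro enol lactone) | CC(=O)O[C@@H]1C[C@@]23COC(=O)C2=CC[C@@H]2[C@@H]3[C@@](C)(CC(=O)[C@]23C(=O)OC=C3)[C@@H]1C | intermediate
26 | CNP0308057.1 (14,15-epoxide of 25) | CC(=O)O[C@@H]1C[C@@]23COC(=O)C2=CC[C@@H]2[C@@H]3[C@@](C)(CC(=O)[C@]23C(=O)O[C@H]2O[C@H]23)[C@@H]1C | target

**Totals.** 16 steps in all; the longest linear sequence is 16 steps (1 → 26), with 10 and 22 entering as purchased fragments.

**Steps most likely to fail, with fallbacks**

Step 8. The cycloaddition may be slow at the hindered C5–C10 bond, so that migration of the butenolide double bond towards the C7 ketone (and cycloaddition of that isomer to a five-membered ring) or erosion of endo and facial selectivity competes. The fallback sets out from 9 and returns at 18, replacing steps 6–10. Keto ester 9 is vinylated (NaH, THF) with commercial 3,4-dichlorofuran-2(5H)-one, which reacts at C4, to give the chlorobutenolide keto ester F1. Deallylation and decarboxylation (Pd(PPh3)4, morpholine; the vinyl chloride is inert) give the α-chlorobutenolide triene F2. Its halogen-activated dienophile should cyclise at lower temperature (PhMe, 110 °C) to the 4β-chloro adduct F3. DBU (PhMe, 80 °C) then removes HCl by anti-elimination of the axial chloride with axial H-3 and gives the dienyl lactone ketone F4 directly, without selenium chemistry. Luche reduction (NaBH4, CeCl3·7H2O, MeOH, −40 °C; 1,2-selective, equatorial attack) gives 18.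

Step 15. The free acylfuranone may oligomerise, the ambident furanolate may close through the C12 enolate oxygen, or the spiro centre may form with C14 axial. The fallback sets out from 23 and returns at 25. After Dess–Martin oxidation, thiophenol and Et3N are added so that the acylfuranone is trapped as the sulfide-masked saturated β-keto lactone F5, a non-electrophilic reservoir. K2CO3 with 18-crown-6 in MeCN then effects the 1,6-Michael spirocyclisation of this 2-acylbutyrolactone enolate to the spiro sulfide F6. Oxidation with mCPBA (CH2Cl2, −78 °C) gives the sulfoxide F7, and warming (PhMe, 90 °C, CaCO3) causes syn-elimination towards C15, the only β-hydrogen-bearing carbon, to regenerate the enol lactone 25.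

Step 16. The oxidant may approach the enol lactone from the face syn to C1, giving the epimeric epoxide. The fallback sets out from 25 and returns at 26. NBS in aqueous THF (0 °C) should place bromine on C14 from that same more accessible face and water on the acetal carbon C15 from the opposite face, giving the trans-bromohydrin F8. K2CO3 in acetone then closes the epoxide by displacement of bromide with inversion at C14, which puts the oxygen on the face syn to the C12 carbonyl.

**Further compounds**

F1 | step 8 | allyl (4S,5R,6E)-5-[2-(tert-butyldimethylsilyloxy)ethyl]-2-(4-chloro-5-oxo-2,5-dihydrofuran-3-yl)-4,5-dimethyl-3-oxonona-6,8-dienoate | C=C/C=C/[C@@](C)(CCO[Si](C)(C)C(C)(C)C)[C@H](C)C(=O)C(C(=O)OCC=C)C1=C(Cl)C(=O)OC1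
F2 | step 8 | 3-chloro-4-[(3S,4R,5E)-4-[2-(tert-butyldimethylsilyloxy)ethyl]-3,4-dimethyl-2-oxoocta-5,7-dienyl]furan-2(5H)-one | C=C/C=C/[C@@](C)(CCO[Si](C)(C)C(C)(C)C)[C@H](C)C(=O)CC1=C(Cl)C(=O)OC1
F3 | step 8 | 4β-chloro-12-(tert-butyldimethylsilyloxy)-7-oxo-13,14,15,16-tetranorclerod-1-en-18,19-olide | O=C1C[C@@]23COC(=O)[C@]2(Cl)CC=C[C@@H]3[C@@](C)(CCO[Si](C)(C)C(C)(C)C)[C@@H]1C
F4 | step 8 | 12-(tert-butyldimethylsilyloxy)-7-oxo-13,14,15,16-tetranorcleroda-1,3-dien-18,19-olide | O=C1C[C@@]23COC(=O)C2=CC=C[C@@H]3[C@@](C)(CCO[Si](C)(C)C(C)(C)C)[C@@H]1C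
F5 | step 15 | 7α-acetoxy-12-oxo-14-(phenylthio)cleroda-1,3-diene-18,19:16,15-diolide (C13 and C14 epimers) | CC(=O)O[C@@H]1C[C@@]23COC(=O)C2=CC=C[C@@H]3[C@@](C)(CC(=O)C2C(=O)OCC2Sc4ccccc4)[C@@H]1C
F6 | step 15 | 7α-acetoxy-12-oxo-14-(phenylthio)-1,13-cycloclerod-3-ene-18,19:16,15-diolide (C14 epimers) | CC(=O)O[C@@H]1C[C@@]23COC(=O)C2=CC[C@@H]2[C@@H]3[C@@](C)(CC(=O)[C@]23C(=O)OCC3Sc4ccccc4)[C@@H]1C
F7 | step 15 | sulfoxide of F6 | CC(=O)O[C@@H]1C[C@@]23COC(=O)C2=CC[C@@H]2[C@@H]3[C@@](C)(CC(=O)[C@]23C(=O)OCC3S(=O)c4ccccc4)[C@@H]1C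
F8 | step 16 | 14-bromo-15-hydroxy derivative of 25 (trans-bromohydrin; bromine syn to C1 and hydroxyl syn to C12) | CC(=O)O[C@@H]1C[C@@]23COC(=O)C2=CC[C@@H]2[C@@H]3[C@@](C)(CC(=O)[C@]23C(=O)O[C@@H](O)[C@@H]3Br)[C@@H]1C
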